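## Retrosynthetic overview

1. The target is the peripheral double epoxide of a (1(10)E,4E)-germacradienolide carrying the 8β-tiglate; its exocyclic methylene comes from Eschenmoser methylenation of the 13-nor lactone.
2. The ten-membered ring is opened at C3–C4: intramolecular B-alkyl Suzuki–Miyaura coupling joins a C3 borane (from the terminal C2=C3 alkene of a C10=C1–C2=C3 diene) to an (E)-C4 alkenyl iodide on a monocyclic γ-lactone.
3. Enabling feature: the C4–O–C5 oxirane is an epoxidised (E)-trisubstituted C4=C5 alkene of the ten-membered ring, so C4 is a methyl-bearing sp2 carbon. Its neighbour C3 is a CH2 homoallylic to C1=C10 (the later C1–O–C10 oxirane). C3–C4 is therefore an sp3–sp2 bond between two alkene-derived termini that leave adjacent carbons (C6, C7) of the trans-fused γ-lactone (C6, C7, C11, C12, O).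
4. The seco-lactone comes from an auxiliary-controlled syn-aldol (C6–C7) of (E)-3-iodobut-2-enal with a succinate thiazolidinethione, chelation-controlled propargylation (C8–C9), tigloylation and lactonisation, then carboalumination/hydroxymethylation and methylenation to build the diene.
5. Ring order: γ-lactone (step 9), then ten-membered carbocycle (step 13), then both oxiranes in one operation (step 15).

Key step: step 13

Remark on the chemistry: the target is read as (1R,4R,5R,6S,7R,8R,10R)-8β-tigloyloxy-1β,10α:4α,5β-diepoxygermacr-11(13)-en-12,6α-olide. Germacrane numbering (C1–C10 ring, C11–C13 lactone carbons, C14 on C10, C15 on C4) is used for positions in all intermediates.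

## Route

Step 1
Reactants: 1 but-2-yn-1-ol
Product: 3 (E)-3-iodobut-2-en-1-ol, via alkenylzirconocene chloride 2 (not isolated)
Conditions: i-Bu2AlH (1 equiv), THF, 0 °C; Cp2ZrCl2 + i-Bu2AlH (1.2 equiv each, forms Cp2Zr(H)Cl), 0 °C → rt; I2, −78 → 0 °C
Reagents that add atoms: iodine, II
Why: syn-hydrozirconation of the alkyne (Schwartz reagent made in situ) should place zirconium on the methyl-bearing carbon remote from the aluminium alkoxide, and iodinolysis with retention gives the (E)-alkenyl iodide (hydrozirconation–iodination).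

Step 2
Reactants: 3 (E)-3-iodobut-2-en-1-ol
Product: 4 (E)-3-iodobut-2-enal
Conditions: MnO2, CH2Cl2, rt
Reagents that add atoms: none
Why: MnO2 oxidation of a primary allylic alcohol should stop at the enal and leave the C–I bond and the alkene geometry untouched (allylic oxidation).

Step 3
Reactants: 5 (S)-4-benzyl-1,3-thiazolidine-2-thione; 6 4-tert-butoxy-4-oxobutanoic acid
Product: 7 tert-butyl 4-[(4S)-4-benzyl-2-thioxo-1,3-thiazolidin-3-yl]-4-oxobutanoate
Conditions: DCC, DMAP (cat.), CH2Cl2, 0 °C → rt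
Reagents that add atoms: none
Why: carbodiimide activation of the acid and DMAP-catalysed N-acylation of the thiazolidinethione (Steglich-type coupling) should give the imide directly.

Step 4
Reactants: 7 tert-butyl 4-[(4S)-4-benzyl-2-thioxo-1,3-thiazolidin-3-yl]-4-oxobutanoate; 4 (E)-3-iodobut-2-enal
Product: 8 tert-butyl (3S,4S,5E)-3-{[(4S)-4-benzyl-2-thioxo-1,3-thiazolidin-3-yl]carbonyl}-4-hydroxy-6-iodohept-5-enoate
Conditions: TiCl4, i-Pr2NEt, N-methylpyrrolidinone, CH2Cl2, 0 °C; then 4, −78 °C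
Reagents that add atoms: none
Why: titanium-enolate aldol in its Evans-syn mode (Crimmins aldol), in which the Z-enolate should add through the non-chelated chair transition state on the face away from the benzyl group and so set C7 and C6 as the syn pair; the tert-butyl ester blocks premature lactonisation and the reaction is kept at −78 °C to spare it.

Step 5
Reactants: 8 tert-butyl (3S,4S,5E)-3-{[(4S)-4-benzyl-2-thioxo-1,3-thiazolidin-3-yl]carbonyl}-4-hydroxy-6-iodohept-5-enoate
Product: 9 tert-butyl (3S,4S,5E)-3-{[(4S)-4-benzyl-2-thioxo-1,3-thiazolidin-3-yl]carbonyl}-6-iodo-4-(methoxymethoxy)hept-5-enoate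
Conditions: MOMCl, i-Pr2NEt, CH2Cl2, 0 °C → rt
Reagents that add atoms: chloromethyl methyl ether, COCCl
Why: O-alkylation of the secondary alcohol under a hindered amine base (MOM ether formation) installs a chelating protecting group on O6 for step 7.

Step 6
Reactants: 9 tert-butyl (3S,4S,5E)-3-{[(4S)-4-benzyl-2-thioxo-1,3-thiazolidin-3-yl]carbonyl}-6-iodo-4-(methoxymethoxy)hept-5-enoate
Product: 10 tert-butyl (3S,4S,5E)-3-formyl-6-iodo-4-(methoxymethoxy)hept-5-enoate
Conditions: i-Bu2AlH, CH2Cl2, −78 °C; aq. KNaC4H4O6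
Reagents that add atoms: none
Why: the activated N-acyl thiazolidinethione should be reduced by i-Bu2AlH to a stable tetrahedral aluminium adduct that releases the aldehyde on work-up (reductive auxiliary cleavage), while the tert-butyl ester is inert at −78 °C.

Step 7
Reactants: 10 tert-butyl (3S,4S,5E)-3-formyl-6-iodo-4-(methoxymethoxy)hept-5-enoate; 11 tributyl(propa-1,2-dien-1-yl)stannane
Product: 12 tert-butyl (3R,4S,5E)-3-[(1R)-1-hydroxybut-3-yn-1-yl]-6-iodo-4-(methoxymethoxy)hept-5-enoate
Conditions: MgBr2·OEt2, CH2Cl2, −20 → 0 °C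
Reagents that add atoms: none
Why: chelation-controlled SE2′ propargylation with the allenylstannane, in which MgBr2 bridges the aldehyde and the O6 MOM ether and attack anti to both the C6 substituent (1,3-anti) and the C7 side chain (1,2-anti, Cram-chelate), which reinforce each other in this 2,3-syn aldehyde, should set C8 as R.

Step 8
Reactants: 12 tert-butyl (3R,4S,5E)-3-[(1R)-1-hydroxybut-3-yn-1-yl]-6-iodo-4-(methoxymethoxy)hept-5-enoate; 13 (E)-2-methylbut-2-enoyl chloride
Product: 14 tert-butyl (3R,4S,5E)-6-iodo-4-(methoxymethoxy)-3-{(1R)-1-[(E)-2-methylbut-2-enoyloxy]but-3-yn-1-yl}hept-5-enoate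
Conditions: pyridine, DMAP (cat.), CH2Cl2, 0 °C → rt
Reagents that add atoms: none
Why: DMAP-catalysed acylation with retention at C8 installs the final tiglate and caps O8 before O6 is released, so that only the 6,12-lactone can form later.

Step 9
Reactants: 14 tert-butyl (3R,4S,5E)-6-iodo-4-(methoxymethoxy)-3-{(1R)-1-[(E)-2-methylbut-2-enoyloxy]but-3-yn-1-yl}hept-5-enoate
Product: 16 (1R)-1-{(2S,3R)-2-[(E)-2-iodoprop-1-en-1-yl]-5-oxooxolan-3-yl}but-3-yn-1-yl (E)-2-methylbut-2-enoate, via γ-hydroxy acid 15 (not isolated)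
Conditions: ZnBr2, n-PrSH, CH2Cl2, 0 °C → rt
Reagents that add atoms: none
Why: Lewis-acid/thiol cleavage removes the MOM ether and the tert-butyl ester without Brønsted-acid ionisation of the allylic C6–O bond, and the γ-hydroxy acid should close the trans-4,5-disubstituted γ-lactone by acyl–oxygen bond formation, so C6 keeps its configuration (lactonisation).

Step 10
Reactants: 16 (1R)-1-{(2S,3R)-2-[(E)-2-iodoprop-1-en-1-yl]-5-oxooxolan-3-yl}but-3-yn-1-yl (E)-2-methylbut-2-enoate
Product: 18 (1R,3E)-5-hydroxy-1-{(2S,3R)-2-[(E)-2-iodoprop-1-en-1-yl]-5-oxooxolan-3-yl}-3-methylpent-3-en-1-yl (E)-2-methylbut-2-enoate, via alkenyldimethylalane 17 (not isolated)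
Conditions: Me3Al, Cp2ZrCl2 (25 mol %), CH2Cl2, 0 °C → rt; (CH2O)n, 0 °C → rt
Reagents that add atoms: trimethylaluminium, C[Al](C)C; formaldehyde (as paraformaldehyde), C=O
Why: zirconium-catalysed carboalumination (Negishi) adds CH3 and Al syn across the terminal alkyne with methyl on C10, and trapping of the alkenylalane with formaldehyde proceeds with retention, so the C1=C10 alkene should be formed as the E isomer.

Step 11
Reactants: 18 (1R,3E)-5-hydroxy-1-{(2S,3R)-2-[(E)-2-iodoprop-1-en-1-yl]-5-oxooxolan-3-yl}-3-methylpent-3-en-1-yl (E)-2-methylbut-2-enoate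
Product: 19 (1R,3E)-1-{(2S,3R)-2-[(E)-2-iodoprop-1-en-1-yl]-5-oxooxolan-3-yl}-3-methyl-5-oxopent-3-en-1-yl (E)-2-methylbut-2-enoate
Conditions: MnO2, CH2Cl2, rt
Reagents that add atoms: none
Why: chemoselective MnO2 oxidation of the primary allylic alcohol to the enal under neutral conditions (allylic oxidation).

Step 12
Reactants: 19 (1R,3E)-1-{(2S,3R)-2-[(E)-2-iodoprop-1-en-1-yl]-5-oxooxolan-3-yl}-3-methyl-5-oxopent-3-en-1-yl (E)-2-methylbut-2-enoate
Product: 20 (1R,3E)-1-{(2S,3R)-2-[(E)-2-iodoprop-1-en-1-yl]-5-oxooxolan-3-yl}-3-methylhexa-3,5-dien-1-yl (E)-2-methylbut-2-enoate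
Conditions: Ph3PCH3Br, KN(SiMe3)2, THF, −78 → 0 °C
Reagents that add atoms: methyltriphenylphosphonium bromide, C[P+](c1ccccc1)(c1ccccc1)c1ccccc1.[Br-]
Why: Wittig methylenation, in which the non-stabilised ylide should react with the aldehyde far faster than with the lactone or ester carbonyls at low temperature and give the terminal C2=C3 alkene of the diene.

Step 13
Reactants: 20 (1R,3E)-1-{(2S,3R)-2-[(E)-2-iodoprop-1-en-1-yl]-5-oxooxolan-3-yl}-3-methylhexa-3,5-dien-1-yl (E)-2-methylbut-2-enoate
Product: 22 (3aR,4R,6E,10E,11aR)-6,10-dimethyl-2-oxo-2,3,3a,4,5,8,9,11a-octahydrocyclodeca[b]furan-4-yl (E)-2-methylbut-2-enoate, via B-alkyl-9-BBN borane 21 (not isolated)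
Conditions: 9-BBN-H (1.3 equiv), THF, 0 °C → rt; then syringe-pump addition to Pd(dppf)Cl2 (15 mol %), AsPh3 (30 mol %), Cs2CO3 (3 equiv), DMF/THF/H2O, 45 °C, final 1 mM
Reagents that add atoms: none
Why: 9-BBN should add only to the terminal C2=C3 alkene of the diene (boron on C3) and leave the trisubstituted, conjugated and iodo-substituted alkenes alone; zerovalent palladium then inserts into the C4–I bond with retention, the hydroxyborate transfers the primary C3 alkyl group, and reductive elimination forms the C3–C4 bond (intramolecular B-alkyl Suzuki–Miyaura coupling). The closest known reactions are B-alkyl Suzuki macrocyclisations that close nine- and twelve-membered carbocycles at an (E)-trisubstituted alkene. The ten-membered carbocycle is closed by reductive elimination from an eleven-membered palladacycle, that is a 10-membered ring closure at the sp2 carbon C4, and it turns a monocyclic lactone into the complete bicyclic germacranolide skeleton. No stereocentre is formed; the E geometry of C4=C5 follows from the stereoretentive coupling of the (E)-iodide and that of C1=C10 was fixed in step 10, and together they impose the crown conformation used for facial control in step 15. The step needs ring closure to beat oligomerisation and β-hydride elimination, which pseudo-high dilution, the wide-bite-angle dppf ligand with AsPh3 and the two chains leaving adjacent carbons of the trans-disubstituted lactone should secure. The lactone still lacks its exocyclic methylene here, so no electron-poor 1,1-disubstituted alkene competes for the borane.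

Step 14
Reactants: 22 (3aR,4R,6E,10E,11aR)-6,10-dimethyl-2-oxo-2,3,3a,4,5,8,9,11a-octahydrocyclodeca[b]furan-4-yl (E)-2-methylbut-2-enoate
Product: 25 (3aR,4R,6E,10E,11aR)-6,10-dimethyl-3-methylidene-2-oxo-2,3,3a,4,5,8,9,11a-octahydrocyclodeca[b]furan-4-yl (E)-2-methylbut-2-enoate, via Mannich base 23 (not isolated), via trimethylammonium iodide 24 (not isolated)
Conditions: LiN(SiMe3)2, THF, −78 °C; CH2=NMe2+ I−, −78 → 0 °C; MeI, MeOH, rt; aq. NaHCO3, EtOAc, rt
Reagents that add atoms: N,N-dimethylmethyleneiminium iodide, C=[N+](C)C.[I-]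
Why: the kinetic lithium enolate of the lactone (the tiglate has no α-hydrogen and its γ-deprotonation is slow at −78 °C) should undergo a Mannich reaction, and quaternisation followed by E1cB elimination gives the exocyclic methylene (Eschenmoser methylenation); the transient C11 stereocentre is destroyed.

Step 15
Reactants: 25 (3aR,4R,6E,10E,11aR)-6,10-dimethyl-3-methylidene-2-oxo-2,3,3a,4,5,8,9,11a-octahydrocyclodeca[b]furan-4-yl (E)-2-methylbut-2-enoate
Product: 26 (1R,4R,5R,6S,7R,8R,10R)-8β-[(E)-2-methylbut-2-enoyloxy]-1β,10α:4α,5β-diepoxygermacr-11(13)-en-12,6α-olide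
Conditions: mCPBA (2.5 equiv), NaHCO3, CH2Cl2, 0 °C
Reagents that add atoms: 3-chloroperoxybenzoic acid, OOC(=O)c1cccc(Cl)c1
Why: Prilezhaev epoxidation of the two electron-rich trisubstituted ring alkenes from the outer face of the crown conformer (C14 and C15 both on the β face, trans ring fusion) should give by syn addition the two trans-epoxides, 1β,10α (1R,10R) and 4α,5β (4R,5R), while the methylene lactone and the tiglate are too electron-poor to react.

## Compound list

1 | but-2-yn-1-ol | CC#CCO | starting material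
2 | [(E)-4-(diisobutylalumanyloxy)but-2-en-2-yl]chloridozirconocene (cyclopentadienyl rings drawn σ-bound) | CC(C)C[Al](CC(C)C)OC/C=C(\C)[Zr](Cl)(C1C=CC=C1)C1C=CC=C1 | intermediate
3 | (E)-3-iodobut-2-en-1-ol | C/C(I)=C\CO | intermediate
4 | (E)-3-iodobut-2-enal | C/C(I)=C\C=O | intermediate
5 | (S)-4-benzyl-1,3-thiazolidine-2-thione | S=C1N[C@@H](Cc2ccccc2)CS1 | starting material
6 | 4-tert-butoxy-4-oxobutanoic acid | CC(C)(C)OC(=O)CCC(=O)O | starting material
7 | tert-butyl 4-[(4S)-4-benzyl-2-thioxo-1,3-thiazolidin-3-yl]-4-oxobutanoate | CC(C)(C)OC(=O)CCC(=O)N1[C@@H](Cc2ccccc2)CSC1=S | intermediate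
8 | tert-butyl (3S,4S,5E)-3-{[(4S)-4-benzyl-2-thioxo-1,3-thiazolidin-3-yl]carbonyl}-4-hydroxy-6-iodohept-5-enoate | CC(C)(C)OC(=O)C[C@@H]([C@H](O)/C=C(\C)I)C(=O)N1[C@@H](Cc2ccccc2)CSC1=S | intermediate
9 | tert-butyl (3S,4S,5E)-3-{[(4S)-4-benzyl-2-thioxo-1,3-thiazolidin-3-yl]carbonyl}-6-iodo-4-(methoxymethoxy)hept-5-enoate | CC(C)(C)OC(=O)C[C@@H]([C@H](OCOC)/C=C(\C)I)C(=O)N1[C@@H](Cc2ccccc2)CSC1=S | intermediate
10 | tert-butyl (3S,4S,5E)-3-formyl-6-iodo-4-(methoxymethoxy)hept-5-enoate | CC(C)(C)OC(=O)C[C@@H]([C@H](OCOC)/C=C(\C)I)C=O | intermediate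
11 | tributyl(propa-1,2-dien-1-yl)stannane | C=C=C[Sn](CCCC)(CCCC)CCCC | starting material
12 | tert-butyl (3R,4S,5E)-3-[(1R)-1-hydroxybut-3-yn-1-yl]-6-iodo-4-(methoxymethoxy)hept-5-enoate | CC(C)(C)OC(=O)C[C@@H]([C@H](OCOC)/C=C(\C)I)[C@H](O)CC#C | intermediate
13 | (E)-2-methylbut-2-enoyl chloride (tigloyl chloride) | C/C=C(\C)C(=O)Cl | starting material
14 | tert-butyl (3R,4S,5E)-6-iodo-4-(methoxymethoxy)-3-{(1R)-1-[(E)-2-methylbut-2-enoyloxy]but-3-yn-1-yl}hept-5-enoate | CC(C)(C)OC(=O)C[C@@H]([C@H](OCOC)/C=C(\C)I)[C@H](OC(=O)/C(C)=C/C)CC#C | intermediate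
15 | (3S,4S,5E)-4-hydroxy-6-iodo-3-{(1R)-1-[(E)-2-methylbut-2-enoyloxy]but-3-yn-1-yl}hept-5-enoic acid | OC(=O)C[C@@H]([C@H](O)/C=C(\C)I)[C@H](OC(=O)/C(C)=C/C)CC#C | intermediate
16 | (1R)-1-{(2S,3R)-2-[(E)-2-iodoprop-1-en-1-yl]-5-oxooxolan-3-yl}but-3-yn-1-yl (E)-2-methylbut-2-enoate | C1C(=O)O[C@H](/C=C(\C)I)[C@H]1[C@H](OC(=O)/C(C)=C/C)CC#C | intermediate
17 | dimethyl[(1E)-alkenyl]alane of 16 (Al on C1, new methyl on C10, cis to each other) | C1C(=O)O[C@H](/C=C(\C)I)[C@H]1[C@H](OC(=O)/C(C)=C/C)C/C(C)=C/[Al](C)C | intermediate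
18 | (1R,3E)-5-hydroxy-1-{(2S,3R)-2-[(E)-2-iodoprop-1-en-1-yl]-5-oxooxolan-3-yl}-3-methylpent-3-en-1-yl (E)-2-methylbut-2-enoate | C1C(=O)O[C@H](/C=C(\C)I)[C@H]1[C@H](OC(=O)/C(C)=C/C)C/C(C)=C/CO | intermediate
19 | (1R,3E)-1-{(2S,3R)-2-[(E)-2-iodoprop-1-en-1-yl]-5-oxooxolan-3-yl}-3-methyl-5-oxopent-3-en-1-yl (E)-2-methylbut-2-enoate | C1C(=O)O[C@H](/C=C(\C)I)[C@H]1[C@H](OC(=O)/C(C)=C/C)C/C(C)=C/C=O | intermediate
20 | (1R,3E)-1-{(2S,3R)-2-[(E)-2-iodoprop-1-en-1-yl]-5-oxooxolan-3-yl}-3-methylhexa-3,5-dien-1-yl (E)-2-methylbut-2-enoate | C1C(=O)O[C@H](/C=C(\C)I)[C@H]1[C@H](OC(=O)/C(C)=C/C)C/C(C)=C/C=C | intermediate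
21 | B-alkyl-9-borabicyclo[3.3.1]nonane from 20 (boron on C3) | C1C(=O)O[C@H](/C=C(\C)I)[C@H]1[C@H](OC(=O)/C(C)=C/C)C/C(C)=C/CCB1C2CCCC1CCC2 | intermediate
22 | (3aR,4R,6E,10E,11aR)-6,10-dimethyl-2-oxo-2,3,3a,4,5,8,9,11a-octahydrocyclodeca[b]furan-4-yl (E)-2-methylbut-2-enoate (8β-tigloyloxy-13-norgermacra-1(10)E,4E-dien-12,6α-olide) | C1C(=O)O[C@H]2[C@H]1[C@H](OC(=O)/C(C)=C/C)C/C(C)=C/CC/C(C)=C/2 | intermediate
23 | 11-(dimethylaminomethyl) derivative of 22 (C11 epimers) | CN(C)CC1C(=O)O[C@H]2[C@H]1[C@H](OC(=O)/C(C)=C/C)C/C(C)=C/CC/C(C)=C/2 | intermediate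
24 | 11-(trimethylammoniomethyl) iodide of 22 (C11 epimers) | C[N+](C)(C)CC1C(=O)O[C@H]2[C@H]1[C@H](OC(=O)/C(C)=C/C)C/C(C)=C/CC/C(C)=C/2.[I-] | intermediate
25 | (3aR,4R,6E,10E,11aR)-6,10-dimethyl-3-methylidene-2-oxo-2,3,3a,4,5,8,9,11a-octahydrocyclodeca[b]furan-4-yl (E)-2-methylbut-2-enoate (8β-tigloyloxygermacra-1(10)E,4E,11(13)-trien-12,6α-olide) | C=C1C(=O)O[C@H]2[C@H]1[C@H](OC(=O)/C(C)=C/C)C/C(C)=C/CC/C(C)=C/2 | intermediate
26 | (1R,4R,5R,6S,7R,8R,10R)-8β-[(E)-2-methylbut-2-enoyloxy]-1β,10α:4α,5β-diepoxygermacr-11(13)-en-12,6α-olide | C=C1C(=O)O[C@H]2[C@H]1[C@H](OC(=O)/C(C)=C/C)C[C@@]1(C)O[C@@H]1CC[C@@]1(C)O[C@H]21 | target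

## Step count and risks

Total step count: 15 steps. Longest linear sequence: 14 steps (1 to 26 through steps 1, 2 and 4–15).

Three steps most likely to fail:

Step 13. Intermolecular coupling and oligomerisation, or protodeboronation and β-hydride elimination, may outrun closure of the strained ten-membered ring. The fallback sets out from 20 and comes back at 22. Hydroboration as before to 21 and oxidation with NaBO3·4H2O should give the primary alcohol F1. I2, PPh3 and imidazole convert it into the primary iodide F2. Zinc insertion into the C(sp3)–I bond (Zn dust, LiCl, THF, rt) gives the alkylzinc iodide F3. Slow addition of F3 to Pd2(dba)3/tri(2-furyl)phosphine in THF/N-methylpyrrolidinone closes the same C3–C4 bond by intramolecular Negishi coupling, without base or water, to 22.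

Step 14. The amide base may deprotonate the γ-methyl group of the tiglate or add to an ester, so that enolate formation and aminomethylation become unselective. The fallback sets out from 22 and comes back at 23. Soft enolisation with Me3SiOTf/Et3N in CH2Cl2 should give the silyl ketene acetal F4 of the lactone. A Mukaiyama–Mannich reaction of F4 with CH2=NMe2+ I− then gives Mannich base 23, which is quaternised and eliminated as in step 14.

Step 15. The peracid may attack a minor ring conformer and so reach the wrong face of one alkene, or acid may trigger transannular opening of the first-formed 1,10-epoxide by the C4=C5 alkene. The fallback sets out from 25 and comes back at 26. It replaces substrate control by reagent control: dioxirane epoxidation with the D-fructose-derived Shi ketone (KHSO5, K2CO3, Bu4NHSO4, MeCN/dimethoxymethane/aq. Na2B4O7, 0 °C). Its spiro transition state is expected to give the (R,R)-epoxide from each (E)-trisubstituted alkene, the same sense as required at C1/C10 and C4/C5, under non-acidic conditions. It makes no new compound (F0).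

Further compounds
F1 | step 13 | (1R,3E)-6-hydroxy-1-{(2S,3R)-2-[(E)-2-iodoprop-1-en-1-yl]-5-oxooxolan-3-yl}-3-methylhex-3-en-1-yl (E)-2-methylbut-2-enoate | C1C(=O)O[C@H](/C=C(\C)I)[C@H]1[C@H](OC(=O)/C(C)=C/C)C/C(C)=C/CCO
F2 | step 13 | (1R,3E)-6-iodo-1-{(2S,3R)-2-[(E)-2-iodoprop-1-en-1-yl]-5-oxooxolan-3-yl}-3-methylhex-3-en-1-yl (E)-2-methylbut-2-enoate | C1C(=O)O[C@H](/C=C(\C)I)[C@H]1[C@H](OC(=O)/C(C)=C/C)C/C(C)=C/CCI
F3 | step 13 | alkylzinc iodide from F2 (zinc on C3) | C1C(=O)O[C@H](/C=C(\C)I)[C@H]1[C@H](OC(=O)/C(C)=C/C)C/C(C)=C/CC[Zn]I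
F4 | step 14 | trimethylsilyl ketene acetal of lactone 22 (2-trimethylsilyloxy-4,5-dihydrofuran form) | C1=C(O[Si](C)(C)C)O[C@H]2[C@H]1[C@H](OC(=O)/C(C)=C/C)C/C(C)=C/CC/C(C)=C/2
F0 | step 15 | none | none
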